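**Retrosynthetic overview**
- Target 18 ⇒ labd-7-ene-2α,15-diol 16 + ferulic acid 17; the primary alcohol is esterified last by a chemoselective Mitsunobu reaction.
- 16 ⇒ acyclic triene sulfone 15. One radical cascade closes ring A (C4–C5) and then ring B (C10–C9), and ends by loss of PhSO2• from C7, which places the alkene at C7=C8. The C2 carbinol controls C5, C9 and C10.
- 15 ⇒ allyl sulfone 4 (C7–C17, with C13 from (R)-citronellol) + allylic bromide 12 (C1–C6, C10, C18–C20, with C2 from (S)-epichlorohydrin), joined at C6–C7 by sulfonyl-carbanion alkylation.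
- 12 ⇒ (S)-epichlorohydrin by isopropenyl and acetylide epoxide openings, then alkyne carboalumination (E-C5=C10).

Assumption: atoms carry labdane numbers (C1–C20) from fragment to target; the sulfone-bearing C7 of 15 is an uncontrolled epimer mixture because the key step erases it.

**Step 1**
Reactants: 1 (R)-citronellol
Product: 2 (2E,6R)-2,6-dimethyloct-2-ene-1,8-diol
Conditions: SeO2 (0.2 equiv), t-BuOOH (3 equiv), salicylic acid (0.1 equiv), CH2Cl2, 23 °C
Reagents that add atoms: tert-butyl hydroperoxide CC(C)(C)OO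
Why: Sharpless–Umbreit allylic oxidation (SeO2 ene reaction, then [2,3]-sigmatropic shift) hydroxylates only the (E)-methyl of the trisubstituted alkene; the saturated primary alcohol is inert and the C13 stereocentre comes unchanged from the chiral pool.

**Step 2**
Reactants: 2 (2E,6R)-2,6-dimethyloct-2-ene-1,8-diol
Product: 4 (3R,6E)-3,7-dimethyl-8-(phenylsulfonyl)oct-6-en-1-ol, via allylic bromide 3 (not isolated)
Conditions: NBS (1.2 equiv), Me2S (1.5 equiv), CH2Cl2, −20 → 0 °C; aqueous wash, no purification; PhSO2Na (1.5 equiv), DMF, 23 °C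
Reagents that add atoms: sodium benzenesulfinate [Na+].[O-]S(=O)c1ccccc1; N-bromosuccinimide O=C1CCC(=O)N1Br (bromine of 3 only)
Why: Corey–Kim halogenation converts only the allylic hydroxyl (the saturated alkoxysulfonium salt reverts to the alcohol on washing), and SN2 attack of sulfinate sulfur on the primary allylic bromide gives the allyl sulfone with the E-alkene intact.

**Step 3**
Reactants: 5 (S)-epichlorohydrin
Product: 6 (2S)-1-chloro-4-methylpent-4-en-2-ol
Conditions: isopropenylMgBr (1.2 equiv), CuI (0.1 equiv), THF, −40 → −20 °C; aqueous work-up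
Reagents that add atoms: isopropenylmagnesium bromide CC(=C)[Mg]Br
Why: Copper-catalysed Grignard opening of the epoxide at its CH2 terminus is faster than chloride displacement, so the C–O stereocentre (future C2) is never a reaction site and keeps its configuration.

**Step 4**
Reactants: 6 (2S)-1-chloro-4-methylpent-4-en-2-ol
Product: 8 (4S)-2-methylhept-1-en-6-yn-4-ol, via epoxide 7 (not isolated)
Conditions: LiC≡CH·H2NCH2CH2NH2 (3 equiv), DMSO, 5 → 23 °C; aqueous work-up
Reagents that add atoms: lithium acetylide (ethylenediamine complex) [Li]C#C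
Why: Williamson closure to the terminal epoxide, then SN2 opening at CH2 by acetylide (epoxide alkynylation), builds the C1–C10 bond without touching the carbinol stereocentre.

**Step 5**
Reactants: 8 (4S)-2-methylhept-1-en-6-yn-4-ol
Product: 11 (2E,5S)-3,7-dimethylocta-2,7-diene-1,5-diol, via alkenylalane 9 (not isolated), via dilithium bis-alanate 10 (not isolated)
Conditions: Me3Al (3 equiv), Cp2ZrCl2 (0.25 equiv), CH2Cl2, 0 → 23 °C; volatiles removed; n-BuLi (2.2 equiv), THF, −78 °C; (CH2O)n (5 equiv), −78 → 23 °C; aq. potassium sodium tartrate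
Reagents that add atoms: trimethylaluminium C[Al](C)C; paraformaldehyde (as formaldehyde) C=O; n-butyllithium CCCC[Li] (butyl groups and lithium of 10 only)
Why: Negishi zirconium-catalysed carboalumination adds Me and Al syn across the terminal alkyne with methyl on the internal carbon, which fixes the E-trisubstituted C5=C10 alkene and installs C20; the alanate is hydroxymethylated with retention and the isopropenyl group is inert.

**Step 6**
Reactants: 11 (2E,5S)-3,7-dimethylocta-2,7-diene-1,5-diol
Product: 12 (4S,6E)-8-bromo-2,6-dimethylocta-1,6-dien-4-ol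
Conditions: NBS (1.2 equiv), Me2S (1.5 equiv), CH2Cl2, −20 → 0 °C
Reagents that add atoms: N-bromosuccinimide O=C1CCC(=O)N1Br
Why: Corey–Kim bromination is selective for the primary allylic hydroxyl over the secondary homoallylic one and proceeds without allylic transposition or loss of E-geometry.

**Step 7**
Reactants: 4 (3R,6E)-3,7-dimethyl-8-(phenylsulfonyl)oct-6-en-1-ol; 12 (4S,6E)-8-bromo-2,6-dimethylocta-1,6-dien-4-ol
Product: 15 (3R,6E,10E,13S)-3,7,11,15-tetramethyl-8-(phenylsulfonyl)hexadeca-6,10,15-triene-1,13-diol (epimer mixture at the sulfone carbon), via dilithiated sulfone 13 (not isolated), via lithium alkoxide 14 (not isolated)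
Conditions: 4, n-BuLi (2.1 equiv), THF–DMPU (4:1), −78 °C; then 12 premixed with LiHMDS (1.0 equiv) in THF at −78 °C; −78 → −20 °C; aqueous work-up
Reagents that add atoms: n-butyllithium CCCC[Li] (lithium of 13 only); lithium hexamethyldisilazide [Li]N([Si](C)(C)C)[Si](C)(C)C (lithium of 14 only)
Why: Julia/Biellmann-type alkylation of a sulfone-stabilised allyl carbanion occurs at the α-carbon by SN2 on the primary allylic bromide with both E-alkenes retained; the new C7 centre forms as an epimer mixture that step 8 erases.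

**Step 8**
Reactants: 15 (3R,6E,10E,13S)-3,7,11,15-tetramethyl-8-(phenylsulfonyl)hexadeca-6,10,15-triene-1,13-diol
Product: 16 (2S,5S,9S,10S,13R)-labd-7-ene-2,15-diol (2α-hydroxylabd-7-en-15-ol; trans-decalin, 2-OH equatorial, 10-Me β, H5 and H9 α)
Conditions: Fe(acac)3 (0.3 equiv), PhSiH3 (2.5 equiv), EtOH/(CH2OH)2 (5:1), 0.01 M, degassed, 60 °C
Reagents that add atoms: none
Why: Proposed new method: hydrogen-atom transfer from the Fe–H species formed from Fe(acac)3 and PhSiH3 goes to the least hindered, most electron-rich 1,1-disubstituted alkene and gives the C4 tertiary radical, which closes ring A by 6-endo attack on C5 and then ring B by 6-endo attack of the C10 radical on C9 through a chair–chair array; the resulting C8 radical is β to the sulfone and expels PhSO2• (SH2′-type β-scission), which fixes the alkene at C7=C8 and converges both C7 epimers, and the sulfonyl radical is reduced to sulfinate by divalent iron so that trivalent iron is regenerated; the C2 hydroxyl stays equatorial in the ring A chair (an axial one would clash with the C4 and C10 methyls), which sets C5 and C10 from C2, and the E-C8=C9 alkene places the side chain equatorial at C9; the closest known reactions are hydrogen-atom-transfer-initiated radical polyene bicyclizations that end on acceptor alkenes, Cp2TiCl-mediated epoxypolyene radical cyclizations, and radical allylations with allyl sulfones.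

**Step 9**
Reactants: 16 (2S,5S,9S,10S,13R)-labd-7-ene-2,15-diol; 17 (E)-ferulic acid
Product: 18 (2S,5S,9S,10S,13R)-2-hydroxylabd-7-en-15-yl (E)-ferulate (CNP0175017.1)
Conditions: 17 (1.1 equiv), PPh3 (1.3 equiv), DIAD (1.3 equiv, slow addition), THF, 0 → 23 °C
Reagents that add atoms: none
Why: Mitsunobu esterification uses the carboxylate, not the less acidic phenol, as nucleophile and displaces only the primary alkoxyphosphonium, because SN2 at the equatorial C2 carbinol would need a β-axial approach blocked by the syn-axial C4 and C10 methyls; no stereocentre and not the E-cinnamate is touched.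

**Compound list**
1 | (R)-citronellol, (3R)-3,7-dimethyloct-6-en-1-ol | OCC[C@H](C)CCC=C(C)C | starting material
2 | (2E,6R)-2,6-dimethyloct-2-ene-1,8-diol | OCC[C@H](C)CC/C=C(\C)CO | intermediate
3 | (3R,6E)-8-bromo-3,7-dimethyloct-6-en-1-ol | OCC[C@H](C)CC/C=C(\C)CBr | intermediate (not isolated)
4 | (3R,6E)-3,7-dimethyl-8-(phenylsulfonyl)oct-6-en-1-ol | OCC[C@H](C)CC/C=C(\C)CS(=O)(=O)c1ccccc1 | intermediate
5 | (S)-epichlorohydrin | ClC[C@@H]1CO1 | starting material
6 | (2S)-1-chloro-4-methylpent-4-en-2-ol | ClC[C@@H](O)CC(C)=C | intermediate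
7 | (2S)-2-(2-methylprop-2-en-1-yl)oxirane | C=C(C)C[C@H]1CO1 | intermediate (not isolated)
8 | (4S)-2-methylhept-1-en-6-yn-4-ol | C#CC[C@@H](O)CC(C)=C | intermediate
9 | (E)-alkenyldimethylalane of 8 (O–AlMe2 alkoxide; Me on C10, Al on C5) | C[Al](C)/C=C(\C)C[C@@H](O[Al](C)C)CC(C)=C | intermediate (not isolated)
10 | dilithium bis(butyldimethylalanate) of 9 | [Li+].[Li+].CCCC[Al-](C)(C)/C=C(\C)C[C@@H](O[Al-](C)(C)CCCC)CC(C)=C | intermediate (not isolated)
11 | (2E,5S)-3,7-dimethylocta-2,7-diene-1,5-diol | OC/C=C(\C)C[C@@H](O)CC(C)=C | intermediate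
12 | (4S,6E)-8-bromo-2,6-dimethylocta-1,6-dien-4-ol | BrC/C=C(\C)C[C@@H](O)CC(C)=C | intermediate
13 | O,C-dilithio derivative of 4 (lithium alkoxide, α-sulfonyl carbanion) | [Li]OCC[C@H](C)CC/C=C(\C)C([Li])S(=O)(=O)c1ccccc1 | intermediate (not isolated)
14 | lithium alkoxide of 12 | BrC/C=C(\C)C[C@@H](O[Li])CC(C)=C | intermediate (not isolated)
15 | (3R,6E,10E,13S)-3,7,11,15-tetramethyl-8-(phenylsulfonyl)hexadeca-6,10,15-triene-1,13-diol, epimer mixture at C8 of this name (labdane C7) | OCC[C@H](C)CC/C=C(\C)C(S(=O)(=O)c1ccccc1)C/C=C(\C)C[C@@H](O)CC(C)=C | intermediate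
16 | (2S,5S,9S,10S,13R)-labd-7-ene-2,15-diol | OCC[C@H](C)CC[C@H]2C(C)=CC[C@H]3C(C)(C)C[C@H](O)C[C@]23C | intermediate
17 | (E)-ferulic acid, (E)-3-(4-hydroxy-3-methoxyphenyl)prop-2-enoic acid | COc1cc(/C=C/C(=O)O)ccc1O | starting material
18 | (2S,5S,9S,10S,13R)-2-hydroxylabd-7-en-15-yl (E)-ferulate | COc1cc(/C=C/C(=O)OCC[C@H](C)CC[C@H]2C(C)=CC[C@H]3C(C)(C)C[C@H](O)C[C@]23C)ccc1O | target

**Step count and risk**
Total: 9 steps. Longest linear sequence: 7 steps (5 → 6 → 8 → 11 → 12 → 15 → 16 → 18, steps 3–9).

Step 8 is the most likely to fail. Hydrogen-atom transfer may also occur at a trisubstituted alkene. The released sulfonyl radical may add to the isopropenyl group and start a chain that isomerises 15. The C7 epimer with an equatorial C–S bond may fragment slowly. Induction from C2 to C5 rests on an equatorial preference that has not been measured in a radical chair. The fallback sets out from 12 and from 2 (through its crude bromide 3) and comes back at 16. Bromide 12 is treated with PhSO2Na in DMF to give (4S,6E)-2,6-dimethyl-8-(phenylsulfonyl)octa-1,6-dien-4-ol F1. F1 is deprotonated with excess LiHMDS in THF–DMPU at −78 °C and alkylated with 3 to give (3R,6E,10E,13S)-3,7,11,15-tetramethyl-9-(phenylsulfonyl)hexadeca-6,10,15-triene-1,13-diol F2. In F2 the sulfone sits on labdane C6, where Pd(dppp)Cl2 (cat.) and LiBHEt3 in THF at 0 °C remove it by hydride delivery to the less substituted allyl terminus without alkene migration, giving (3R,6E,10E,13S)-3,7,11,15-tetramethylhexadeca-6,10,15-triene-1,13-diol F3. F3 is then cyclised in a radical–polar crossover mode with a Co(salen) catalyst (salen = N,N′-bis(3,5-di-tert-butylsalicylidene)ethylenediamine dianion), N-fluoro-2,4,6-trimethylpyridinium tetrafluoroborate and (Me2SiH)2O in HFIP at 0 °C. The C8 cation loses the axial H7 to give 16, and any exocyclic C8(17) isomer is separated.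

Step 7 is the second risk. Both partners carry free hydroxyls, so the carbanion may be quenched, and the product may be alkylated twice. The fallback sets out from 4 and 12 and comes back at 15. Each partner is silylated with TBSCl and imidazole in DMF to give tert-butyl{[(3R,6E)-3,7-dimethyl-8-(phenylsulfonyl)oct-6-en-1-yl]oxy}dimethylsilane F4 and {[(4S,6E)-8-bromo-2,6-dimethylocta-1,6-dien-4-yl]oxy}(tert-butyl)dimethylsilane F5. The monoanion of F4 (n-BuLi 1.05 equiv, THF–DMPU, −78 °C) is alkylated with F5 to give the bis(tert-butyldimethylsilyl) ether of 15 F6, and TBAF in THF returns 15.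

Step 9 is the third risk. The phenol of 17 may compete, or the reaction may stall on the hindered diol. The fallback sets out from 16 and comes back at 18. Diol 16 is heated with Meldrum's acid (1.0 equiv, toluene, 90 °C), which acylates the primary hydroxyl preferentially, to give the malonic half-ester 3-{[(2S,5S,9S,10S,13R)-2-hydroxylabd-7-en-15-yl]oxy}-3-oxopropanoic acid F7. Knoevenagel–Doebner condensation of F7 with vanillin (pyridine, piperidine cat., 60 °C) builds the E-ferulate with loss of CO2 and gives 18 without exposing a free phenol to an acylating agent.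

**Further compounds**
F1 | step 8 | (4S,6E)-2,6-dimethyl-8-(phenylsulfonyl)octa-1,6-dien-4-ol | O=S(=O)(C/C=C(\C)C[C@@H](O)CC(C)=C)c1ccccc1
F2 | step 8 | (3R,6E,10E,13S)-3,7,11,15-tetramethyl-9-(phenylsulfonyl)hexadeca-6,10,15-triene-1,13-diol | OCC[C@H](C)CC/C=C(\C)CC(S(=O)(=O)c1ccccc1)/C=C(\C)C[C@@H](O)CC(C)=C
F3 | step 8 | (3R,6E,10E,13S)-3,7,11,15-tetramethylhexadeca-6,10,15-triene-1,13-diol | OCC[C@H](C)CC/C=C(\C)CC/C=C(\C)C[C@@H](O)CC(C)=C
F4 | step 7 | tert-butyl{[(3R,6E)-3,7-dimethyl-8-(phenylsulfonyl)oct-6-en-1-yl]oxy}dimethylsilane | CC(C)(C)[Si](C)(C)OCC[C@H](C)CC/C=C(\C)CS(=O)(=O)c1ccccc1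
F5 | step 7 | {[(4S,6E)-8-bromo-2,6-dimethylocta-1,6-dien-4-yl]oxy}(tert-butyl)dimethylsilane | BrC/C=C(\C)C[C@@H](O[Si](C)(C)C(C)(C)C)CC(C)=C
F6 | step 7 | bis(tert-butyldimethylsilyl) ether of 15 | CC(C)(C)[Si](C)(C)OCC[C@H](C)CC/C=C(\C)C(S(=O)(=O)c1ccccc1)C/C=C(\C)C[C@@H](O[Si](C)(C)C(C)(C)C)CC(C)=C
F7 | step 9 | 3-{[(2S,5S,9S,10S,13R)-2-hydroxylabd-7-en-15-yl]oxy}-3-oxopropanoic acid | OC(=O)CC(=O)OCC[C@H](C)CC[C@H]2C(C)=CC[C@H]3C(C)(C)C[C@H](O)C[C@]23C
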